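## The problem

Compound 28 is a 2H-chromen-6-ol: a benzene ring fused to a pyran ring whose C2 is a fully substituted ether carbon (S) carrying a methyl group and a thirteen-carbon chain. The chain holds an E-trisubstituted alkene (C3'=C4'), an E-disubstituted alkene (C6'=C7') separated from it by the doubly allylic C5', a tertiary carbinol stereocentre at C8' (S), and a terminal isopropylidene group. C2 and C8' are seven carbon atoms apart, so neither can direct the other. Each must come from reagent control, and because the two diastereomers would be nearly inseparable, each centre should be fixed in its own fragment before the halves are joined. Several groups restrict the conditions: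

- The 6-hydroxy group para to O1 makes the arene a hydroquinone monoether that oxidises easily, so it stays masked until the last step.
- The 2H-chromene is attacked by acid at C3=C4 and opens under light to an o-quinone methide, which would erase C2.
- The tertiary allylic alcohol ionises with acid.
- The skipped diene migrates into conjugation under strong base.

The feature that opens the synthesis is C2 itself. It is bonded to O1, a methyl group, ring carbon C3 and chain carbon C1', so it is the adduct of a carbon nucleophile with C2 of a flat 2-methylbenzopyrylium cation. A 2-methylchromone gives such a cation on O-silylation. Its C4 oxygen can later leave to create C3=C4, and an alkynyl nucleophile brings C1'–C3' in a form that hydrogenation turns into the saturated link.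

## Retrosynthesis

**28 back to 26.** No skeletal bond is cut. The phenol is traced to its triisopropylsilyl ether 27, which fluoride opens under near-neutral conditions. The C6'=C7' alkene of 27 is traced to the alkyne of propargylic alcohol 26. The C8' hydroxyl then serves as the internal director for a trans-hydroalumination, so the E geometry is a consequence of mechanism and not of an olefination with its own selectivity problem.

**26 to bromide 19 and alkynol 24.** The C5'–C6' bond is cut. This cut falls between the two stereocentres and gives a chromene half carrying C2 and a ten-carbon half carrying C8'. The electrophile is a primary allylic bromide and the nucleophile a terminal alkyne. The neighbouring cut at C7'–C8' would create the carbinol centre by addition to a methyl ketone late and with weak control. The forward reaction must be a copper-mediated alkynyl–allyl coupling at the primary carbon, with retention of the E-alkene and tolerance of the tertiary alkoxide.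

**24 back to geraniol 20.** C8' with its methyl group and homoprenyl chain is C3 of geraniol. Only oxygen has to be added and C1 turned into the alkyne terminus. Asymmetric epoxidation of the allylic alcohol gives epoxy alcohol 21, chlorination gives 22, and base-induced fragmentation of the epoxy chloride gives 24 without touching the C–O bond at the stereocentre. No skeletal bond is formed in this branch.

**19 back to keto aldehyde 13 and ylide 14.** The bromide comes from allylic alcohol 18 and that from ester 17. The C3=C4 alkene of 17 is traced through chromanol 16 to the C4 ketone of 15. The C3'=C4' bond of 15 is cut to aldehyde 13 and the stabilised ylide 14, which gives the E-enoate reliably. The ketone is kept until after the olefination so that an aldehyde and an acid-sensitive chromene never meet under acid, and the dehydration is run on a robust ester.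

**13 back to alkyne adduct 11.** The aldehyde is unmasked from diethyl acetal 12, and the C1'–C2' ethylene link of 12 is the hydrogenated alkyne of 11. An alkynyl acetal is chosen because it brings C3' at the aldehyde oxidation level, so no redox step is spent there.

**11 to chromone 7 and alkyne 8 (key disconnection).** The C2–C1' bond is cut. This removes the only ring stereocentre and the whole chain in one stroke and leaves an achiral, flat heteroarene. The forward step activates 7 as the 4-silyloxybenzopyrylium ion 9; a chiral copper acetylide then adds to one face of C2 to give silyl enol ether 10, which is hydrolysed to 11. The step has to control regiochemistry (C2, not C4), enantioface selection, and the acidity of the 2-methyl group.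

**7 back to phenol 1.** The silyl ether comes from phenol 6 and that from methyl ether 5. The pyranone of 5 is cut at O1–C2 and C2–C3 to acetophenone 3 plus ethyl acetate (Claisen condensation, then cyclodehydration). The C4–C4a bond of 3 comes from ortho-acylation of 4-methoxy-2-methylphenol 1. The para position and one ortho position of 1 are blocked, so the acyl group has a single ortho site.

## Roads not taken

**Alternative 1:** Oxygen-tethered Dötz benzannulation. The cut removes three bonds of the benzene ring (C8a–C4a, C5–C6, C6–C7). On heating, chromium carbene A2 would take up its tethered alkyne and one CO and close the benzene and pyran rings together to give chromenol A1.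

- Merits: two rings in one step, no chromone preparation, and no C4 oxygen to remove afterwards. In ring construction it is shorter than the chosen plan, which spends four steps on the chromone and two on deleting the C4 carbonyl.
- Weak points:
  - A2 carries a tertiary, allylic alkoxy group on the carbene carbon. Such complexes are hard to make from a hindered tertiary alcohol and ionise easily.
  - The benzannulation creates no stereocentre, so C2 would have to be set beforehand by an asymmetric addition to a methyl alkyl ketone, the very problem the tertiary ether poses.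
  - Stoichiometric Cr(CO)6 is needed.
  - A1 ends at the homoprenyl stage. Reaching the allylic alcohol level of 18 would need an E-selective allylic oxidation (SeO2) next to a free hydroquinone-type phenol and a chromene.
- Comparison: the chosen plan sets against the ring-forming economy a catalytic C–C bond formation that installs C2 and the C1'–C3' unit at the correct oxidation level in one step from a cheap arene.

**Alternative 2:** One-carbon ring expansion of a benzofuranone. The cut removes C4 (bonds C3–C4 and C4–C4a). Trimethylsilyldiazomethane with BF3·OEt2 would add to the ketone of benzofuranone A4, and aryl migration with loss of N2 would give chroman-3-one A3 after protodesilylation.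

- Merits: the quaternary centre is made at the five-membered ketone stage, where asymmetric α-allylation of such enolates is well developed. A3 cannot racemise by retro-oxa-Michael opening, a real advantage over the 4-chromanones 11–15 of the chosen route.
- Weak points:
  - Migration of the aryl carbon must win over migration of the oxygenated quaternary carbon, and epoxide formation and double homologation compete.
  - The carbonyl ends at C3, so the C3=C4 alkene must come from a homobenzylic alcohol by sulfonate elimination, and chroman-3-ones enolise and oxidise readily.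
  - The allyl group still needs hydroboration and oxidation to reach the C3' aldehyde, where adduct 11 needs only hydrogenation and hydrolysis.
  - The diazo reagent is toxic and awkward on scale.
- Comparison: the route is longer by the benzofuranone synthesis and the extra chain steps. The chosen plan has the racemisation risk of its chromanones to set against this, and meets it by keeping those intermediates away from strong base.

**Alternative 3:** Late asymmetric alkenylzinc addition to sulcatone. The cut is C7'–C8'. Terminal alkyne A6 would be hydrozirconated with Cp2Zr(H)Cl and transmetalated with Me2Zn, and the E-alkenylzinc added to ketone A7 under Ti(OiPr)4 and a chiral bis(sulfonamide) diol to give A5, the silyl ether of the target.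

- Merits: this is the more convergent endgame. The E-alkene and the carbinol form in one step from a commercial ketone, the three-step synthesis of 24 disappears, and so does the hydride reduction. In step count it is better than the chosen endgame by about three steps.
- Weak points:
  - The ketone offers the catalyst only a methyl group against an unbranched CH2CH2 chain, the hard case for enantioface selection in ketone additions.
  - Any shortfall appears as a C8' epimer that the remote C2 centre will not help to separate or even to measure.
  - The alternative does not say how C2 of A6 is made; it needs a chromene synthesis such as the present one, for instance ethynylation of bromide 19.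
- Comparison: the chosen plan sets certainty at C8' against the shorter endgame. The epoxidation of 20 fixes that centre in a small fragment, 24, whose purity can be checked before it is committed.

Key step: step 5

Assumption: the sense of induction of the copper bis(oxazoline) catalyst on a 2-methylbenzopyrylium ion cannot be predicted with confidence, so the ligand antipode that delivers the (R)-adduct 11 is the one used (both antipodes are commercial).

## Route

Step 1
Reactants: 1 4-methoxy-2-methylphenol
Product: 3 1-(2-hydroxy-5-methoxy-3-methylphenyl)ethan-1-one, via aryl acetate 2 (not isolated)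
Conditions: Ac2O (1.2 equiv), BF3·OEt2 (3 equiv), 0 → 90 °C; then H2O
Reagents that add atoms: acetic anhydride, CC(=O)OC(C)=O
Why: O-Acetylation followed in the same flask by a BF3-promoted Fries rearrangement; the para position carries OMe and one ortho position carries methyl, so the acyl group goes to the single free ortho carbon, where the chelated o-hydroxy ketone is the thermodynamic sink, and BF3 does not cleave the methyl ether.

Step 2
Reactants: 3 1-(2-hydroxy-5-methoxy-3-methylphenyl)ethan-1-one
Product: 5 6-methoxy-2,8-dimethyl-4H-chromen-4-one, via 1,3-diketone 4 (not isolated)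
Conditions: NaH (4 equiv), EtOAc (5 equiv), THF, reflux; aq. HCl quench; then conc. HCl (cat.), AcOH, 90 °C
Reagents that add atoms: ethyl acetate, CCOC(C)=O
Why: Claisen condensation of the phenoxide–enolate with ethyl acetate gives the aroylacetone, and acid-catalysed cyclodehydration closes the pyranone; this is the classical 2-methylchromone synthesis.

Step 3
Reactants: 5 6-methoxy-2,8-dimethyl-4H-chromen-4-one
Product: 6 6-hydroxy-2,8-dimethyl-4H-chromen-4-one
Conditions: BBr3 (3 equiv), CH2Cl2, −78 °C → rt; then H2O
Reagents that add atoms: none
Why: Lewis-acid cleavage of the aryl methyl ether; the chromone carbonyl only complexes BBr3, which the extra equivalents allow for.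

Step 4
Reactants: 6 6-hydroxy-2,8-dimethyl-4H-chromen-4-one
Product: 7 2,8-dimethyl-6-[(triisopropylsilyl)oxy]-4H-chromen-4-one
Conditions: TIPSCl (1.2 equiv), imidazole (2.5 equiv), DMF, rt
Reagents that add atoms: chlorotriisopropylsilane, CC(C)[Si](Cl)(C(C)C)C(C)C
Why: Standard phenol silylation; the bulky aryl silyl ether tolerates silyl triflate, acid, hydride and organomagnesium reagents and leaves with fluoride at the end.

Step 5
Reactants: 7 2,8-dimethyl-6-[(triisopropylsilyl)oxy]-4H-chromen-4-one; 8 3,3-diethoxyprop-1-yne
Product: 11 (R)-2-(3,3-diethoxyprop-1-yn-1-yl)-2,8-dimethyl-6-[(triisopropylsilyl)oxy]chroman-4-one, via benzopyrylium triflate 9 (not isolated), via silyl enol ether 10 (not isolated)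
Conditions: 7, TBSOTf (1.0 equiv), CH2Cl2, 40 °C; transferred at −78 °C into CuI (10 mol %), indane-derived bis(oxazoline) ligand (12 mol %), 8 (1.5 equiv), iPr2NEt (1.6 equiv), toluene, −78 → −40 °C; then 1 M HCl, THF, 0 °C
Reagents that add atoms: none
Why: TBSOTf silylates the carbonyl oxygen of 7 and turns the pyranone into the aromatic 4-silyloxybenzopyrylium triflate 9, the only species present that is electrophilic enough for a copper acetylide. CuI, the bis(oxazoline) ligand and iPr2NEt convert 8 into a chiral monovalent copper acetylide, which adds to C2 of 9 to form the C2–C1' bond and silyl enol ether 10; dilute acid hydrolyses 10 to chromanone 11, and no ring is closed. The closest known reaction type is the copper bis(oxazoline)-catalysed enantioselective alkynylation of chromone-derived 4-silyloxybenzopyrylium triflates, which has been carried to 2-substituted chromones and fully substituted C2 ether centres. Attack at C2 and not C4 follows from the silyloxy group, which donates into and shields C4, and from the conjugated enol ether that only C2 attack produces. The C2 stereocentre is set by the catalyst alone: the ion pair meets the copper–carbon bond inside the pocket of the twofold-symmetric ligand, whose indane walls must tell the methyl-bearing edge of the cation from its C3–H edge, so the reaction is run cold in toluene to keep the ion pair tight. The acidic 2-methyl protons of 9 can be removed by the amine to give a 2-methylene-2H-chromene, but this is reversible and is held back by a hindered base in small excess at low temperature. Pre-forming 9 with no excess TBSOTf keeps silyl triflate away from the acetal of 8, and the alkynyl acetal, slow to ionise, outlasts the brief hydrolysis of 10.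

Step 6
Reactants: 11 (R)-2-(3,3-diethoxyprop-1-yn-1-yl)-2,8-dimethyl-6-[(triisopropylsilyl)oxy]chroman-4-one
Product: 12 (S)-2-(3,3-diethoxypropyl)-2,8-dimethyl-6-[(triisopropylsilyl)oxy]chroman-4-one
Conditions: H2 (1 atm), 10% Pd/C, EtOAc, Et3N (trace), rt
Reagents that add atoms: none
Why: Heterogeneous hydrogenation of the alkyne to the alkane; at one atmosphere under neutral conditions the aryl ketone, acetal and silyl ether are left alone, and C2 is untouched (the descriptor changes from R to S only because the chain loses priority to C3).

Step 7
Reactants: 12 (S)-2-(3,3-diethoxypropyl)-2,8-dimethyl-6-[(triisopropylsilyl)oxy]chroman-4-one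
Product: 13 3-{(2S)-2,8-dimethyl-4-oxo-6-[(triisopropylsilyl)oxy]chroman-2-yl}propanal
Conditions: pTsOH·H2O (10 mol %), acetone/H2O (10:1), rt
Reagents that add atoms: water, O
Why: Acid-catalysed hydrolysis of an aliphatic acetal; it is fast in dilute acid at room temperature, where the aryl silyl ether is stable and the aryl ketone enolises too slowly for aldol closure, and 13 is used at once.

Step 8
Reactants: 13 3-{(2S)-2,8-dimethyl-4-oxo-6-[(triisopropylsilyl)oxy]chroman-2-yl}propanal; 14 ethyl 2-(triphenylphosphoranylidene)propanoate
Product: 15 ethyl (2E)-5-{(2S)-2,8-dimethyl-4-oxo-6-[(triisopropylsilyl)oxy]chroman-2-yl}-2-methylpent-2-enoate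
Conditions: 14 (1.3 equiv), CH2Cl2, rt
Reagents that add atoms: none
Why: Wittig olefination with a stabilised ylide, which reacts with the aldehyde and not the aryl ketone; reversible oxaphosphetane formation places the ester trans to the chain and gives the E-trisubstituted alkene C3'=C4'.

Step 9
Reactants: 15 ethyl (2E)-5-{(2S)-2,8-dimethyl-4-oxo-6-[(triisopropylsilyl)oxy]chroman-2-yl}-2-methylpent-2-enoate
Product: 16 ethyl (2E)-5-{(2S)-4-hydroxy-2,8-dimethyl-6-[(triisopropylsilyl)oxy]chroman-2-yl}-2-methylpent-2-enoate (both C4 epimers)
Conditions: NaBH4 (1.5 equiv), EtOH, 0 °C → rt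
Reagents that add atoms: none
Why: Borohydride reduces the aryl ketone and leaves the hindered conjugated ester; the C4 configuration does not matter because the next step removes it.

Step 10
Reactants: 16 ethyl (2E)-5-{(2S)-4-hydroxy-2,8-dimethyl-6-[(triisopropylsilyl)oxy]chroman-2-yl}-2-methylpent-2-enoate
Product: 17 ethyl (2E)-5-{(2S)-2,8-dimethyl-6-[(triisopropylsilyl)oxy]-2H-chromen-2-yl}-2-methylpent-2-enoate
Conditions: pTsOH·H2O (5 mol %), toluene, 80 °C, dark; NaHCO3 quench
Reagents that add atoms: none
Why: Acid-catalysed E1 dehydration through the C4 benzylic cation, stabilised by O1; C2 is quaternary, so only the conjugated C3=C4 alkene can form. From here on the chromenes are kept from light.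

Step 11
Reactants: 17 ethyl (2E)-5-{(2S)-2,8-dimethyl-6-[(triisopropylsilyl)oxy]-2H-chromen-2-yl}-2-methylpent-2-enoate
Product: 18 (2E)-5-{(2S)-2,8-dimethyl-6-[(triisopropylsilyl)oxy]-2H-chromen-2-yl}-2-methylpent-2-en-1-ol
Conditions: iBu2AlH (2.5 equiv), CH2Cl2, −78 °C; aq. potassium sodium tartrate
Reagents that add atoms: none
Why: 1,2-Reduction of the conjugated ester to the allylic alcohol by the aluminium hydride; the alkenes and the aryl silyl ether are inert at −78 °C.

Step 12
Reactants: 18 (2E)-5-{(2S)-2,8-dimethyl-6-[(triisopropylsilyl)oxy]-2H-chromen-2-yl}-2-methylpent-2-en-1-ol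
Product: 19 ({(2S)-2-[(3E)-5-bromo-4-methylpent-3-en-1-yl]-2,8-dimethyl-2H-chromen-6-yl}oxy)triisopropylsilane
Conditions: CBr4 (1.3 equiv), PPh3 (1.4 equiv), CH2Cl2, 0 °C
Reagents that add atoms: carbon tetrabromide, BrC(Br)(Br)Br
Why: Appel bromination of a primary allylic alcohol under neutral conditions; the primary bromide forms without allylic transposition or loss of E geometry and is used without storage.

Step 13
Reactants: 20 geraniol
Product: 21 [(2S,3S)-3-methyl-3-(4-methylpent-3-en-1-yl)oxiran-2-yl]methanol
Conditions: Ti(OiPr)4 (5 mol %), L-(+)-diethyl tartrate (7 mol %), tBuOOH (1.5 equiv), 4 Å molecular sieves, CH2Cl2, −20 °C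
Reagents that add atoms: tert-butyl hydroperoxide, CC(C)(C)OO
Why: Sharpless asymmetric epoxidation; the titanium tartrate complex binds the allylic alcohol and the hydroperoxide and delivers oxygen to one face of C2=C3, the L-(+)-tartrate giving the (2S,3S)-epoxide, while the remote 6,7-alkene has no directing hydroxyl and is not touched. C3 becomes C8' of the target.

Step 14
Reactants: 21 [(2S,3S)-3-methyl-3-(4-methylpent-3-en-1-yl)oxiran-2-yl]methanol
Product: 22 (2R,3S)-2-(chloromethyl)-3-methyl-3-(4-methylpent-3-en-1-yl)oxirane
Conditions: PPh3 (1.3 equiv), CCl4, NaHCO3, reflux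
Reagents that add atoms: carbon tetrachloride, ClC(Cl)(Cl)Cl
Why: Appel chlorination of the primary alcohol under buffered neutral conditions that leave the epoxide closed; no stereocentre is touched (the C2 descriptor changes only through the new priority of CH2Cl).

Step 15
Reactants: 22 (2R,3S)-2-(chloromethyl)-3-methyl-3-(4-methylpent-3-en-1-yl)oxirane
Product: 24 (3S)-3,7-dimethyloct-6-en-1-yn-3-ol, via chloroalkenyl alkoxide 23 (not isolated)
Conditions: n-BuLi (3.2 equiv), THF, −40 → −20 °C; then H2O
Reagents that add atoms: none
Why: Base-induced fragmentation of a 2,3-epoxy chloride: deprotonation at CH2Cl opens the epoxide to alkoxide 23, a second equivalent eliminates HCl to the alkyne and a third holds it as the acetylide; the C3–O bond is never broken, so the carbinol configuration is retained.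

Step 16
Reactants: 19 ({(2S)-2-[(3E)-5-bromo-4-methylpent-3-en-1-yl]-2,8-dimethyl-2H-chromen-6-yl}oxy)triisopropylsilane; 24 (3S)-3,7-dimethyloct-6-en-1-yn-3-ol
Product: 26 (6S,10E)-13-{(2S)-2,8-dimethyl-6-[(triisopropylsilyl)oxy]-2H-chromen-2-yl}-2,6,10-trimethyltrideca-2,10-dien-7-yn-6-ol, via bis(bromomagnesium) salt 25 (not isolated)
Conditions: 24 (1.5 equiv), EtMgBr (2.9 equiv), THF, 0 °C → rt; CuCl (10 mol %); then 19, THF, 45 °C; aq. NH4Cl
Reagents that add atoms: none
Why: Copper-catalysed coupling of an alkynylmagnesium reagent with a primary allylic bromide; the alkynylcopper formed by transmetalation bonds to the unhindered CH2 terminus (C5'), the E-alkene is retained, and the aryl silyl ether meets no carbonate or hydroxide base.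

Step 17
Reactants: 26 (6S,10E)-13-{(2S)-2,8-dimethyl-6-[(triisopropylsilyl)oxy]-2H-chromen-2-yl}-2,6,10-trimethyltrideca-2,10-dien-7-yn-6-ol
Product: 27 (6S,7E,10E)-13-{(2S)-2,8-dimethyl-6-[(triisopropylsilyl)oxy]-2H-chromen-2-yl}-2,6,10-trimethyltrideca-2,7,10-trien-6-ol
Conditions: LiAlH4 (4 equiv), THF, 0 °C → reflux; aq. potassium sodium tartrate
Reagents that add atoms: none
Why: Hydroxyl-directed trans-hydroalumination of a propargylic alcohol: the aluminium alkoxide delivers hydride to the near alkyne carbon and the cyclic vinylalanate is protonated on work-up, giving only the E-alkene C6'=C7'; isolated alkenes are inert, and any aryl silyl ether lost here is of no consequence because the next step removes it.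

Step 18
Reactants: 27 (6S,7E,10E)-13-{(2S)-2,8-dimethyl-6-[(triisopropylsilyl)oxy]-2H-chromen-2-yl}-2,6,10-trimethyltrideca-2,7,10-trien-6-ol
Product: 28 (2S)-2-[(3E,6E,8S)-8-hydroxy-4,8,12-trimethyltrideca-3,6,11-trien-1-yl]-2,8-dimethyl-2H-chromen-6-ol
Conditions: Bu4NF (1.2 equiv), AcOH (1.2 equiv), THF, 0 °C, argon, dark
Reagents that add atoms: none
Why: Fluoride cleavage of the aryl silyl ether; acetic acid buffering and exclusion of air and light protect the hydroquinone-type phenol, the chromene and the tertiary allylic alcohol.

## Compound list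

1 | 4-methoxy-2-methylphenol | COc1ccc(O)c(C)c1 | starting material
2 | 4-methoxy-2-methylphenyl acetate | COc1ccc(OC(C)=O)c(C)c1 | intermediate (not isolated)
3 | 1-(2-hydroxy-5-methoxy-3-methylphenyl)ethan-1-one | COc1cc(C)c(O)c(C(C)=O)c1 | intermediate
4 | 1-(2-hydroxy-5-methoxy-3-methylphenyl)butane-1,3-dione | COc1cc(C)c(O)c(C(=O)CC(C)=O)c1 | intermediate (not isolated)
5 | 6-methoxy-2,8-dimethyl-4H-chromen-4-one | COc1cc(C)c2oc(C)cc(=O)c2c1 | intermediate
6 | 6-hydroxy-2,8-dimethyl-4H-chromen-4-one | Cc1cc(=O)c2cc(O)cc(C)c2o1 | intermediate
7 | 2,8-dimethyl-6-[(triisopropylsilyl)oxy]-4H-chromen-4-one | Cc1cc(=O)c2cc(O[Si](C(C)C)(C(C)C)C(C)C)cc(C)c2o1 | intermediate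
8 | 3,3-diethoxyprop-1-yne | C#CC(OCC)OCC | starting material
9 | 4-[(tert-butyldimethylsilyl)oxy]-2,8-dimethyl-6-[(triisopropylsilyl)oxy]chromenylium trifluoromethanesulfonate | Cc1cc(O[Si](C)(C)C(C)(C)C)c2cc(O[Si](C(C)C)(C(C)C)C(C)C)cc(C)c2[o+]1.[O-]S(=O)(=O)C(F)(F)F | intermediate (not isolated)
10 | tert-butyl({(2R)-2-(3,3-diethoxyprop-1-yn-1-yl)-2,8-dimethyl-6-[(triisopropylsilyl)oxy]-2H-chromen-4-yl}oxy)dimethylsilane | CCOC(OCC)C#C[C@@]1(C)C=C(O[Si](C)(C)C(C)(C)C)c2cc(O[Si](C(C)C)(C(C)C)C(C)C)cc(C)c2O1 | intermediate (not isolated)
11 | (R)-2-(3,3-diethoxyprop-1-yn-1-yl)-2,8-dimethyl-6-[(triisopropylsilyl)oxy]chroman-4-one | CCOC(OCC)C#C[C@@]1(C)CC(=O)c2cc(O[Si](C(C)C)(C(C)C)C(C)C)cc(C)c2O1 | intermediate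
12 | (S)-2-(3,3-diethoxypropyl)-2,8-dimethyl-6-[(triisopropylsilyl)oxy]chroman-4-one | CCOC(OCC)CC[C@@]1(C)CC(=O)c2cc(O[Si](C(C)C)(C(C)C)C(C)C)cc(C)c2O1 | intermediate
13 | 3-{(2S)-2,8-dimethyl-4-oxo-6-[(triisopropylsilyl)oxy]chroman-2-yl}propanal | O=CCC[C@@]1(C)CC(=O)c2cc(O[Si](C(C)C)(C(C)C)C(C)C)cc(C)c2O1 | intermediate
14 | ethyl 2-(triphenylphosphoranylidene)propanoate | CCOC(=O)C(C)=P(c1ccccc1)(c1ccccc1)c1ccccc1 | starting material
15 | ethyl (2E)-5-{(2S)-2,8-dimethyl-4-oxo-6-[(triisopropylsilyl)oxy]chroman-2-yl}-2-methylpent-2-enoate | CCOC(=O)/C(C)=C/CC[C@@]1(C)CC(=O)c2cc(O[Si](C(C)C)(C(C)C)C(C)C)cc(C)c2O1 | intermediate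
16 | ethyl (2E)-5-{(2S)-4-hydroxy-2,8-dimethyl-6-[(triisopropylsilyl)oxy]chroman-2-yl}-2-methylpent-2-enoate (both C4 epimers) | CCOC(=O)/C(C)=C/CC[C@@]1(C)CC(O)c2cc(O[Si](C(C)C)(C(C)C)C(C)C)cc(C)c2O1 | intermediate
17 | ethyl (2E)-5-{(2S)-2,8-dimethyl-6-[(triisopropylsilyl)oxy]-2H-chromen-2-yl}-2-methylpent-2-enoate | CCOC(=O)/C(C)=C/CC[C@@]1(C)C=Cc2cc(O[Si](C(C)C)(C(C)C)C(C)C)cc(C)c2O1 | intermediate
18 | (2E)-5-{(2S)-2,8-dimethyl-6-[(triisopropylsilyl)oxy]-2H-chromen-2-yl}-2-methylpent-2-en-1-ol | OC/C(C)=C/CC[C@@]1(C)C=Cc2cc(O[Si](C(C)C)(C(C)C)C(C)C)cc(C)c2O1 | intermediate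
19 | ({(2S)-2-[(3E)-5-bromo-4-methylpent-3-en-1-yl]-2,8-dimethyl-2H-chromen-6-yl}oxy)triisopropylsilane | BrC/C(C)=C/CC[C@@]1(C)C=Cc2cc(O[Si](C(C)C)(C(C)C)C(C)C)cc(C)c2O1 | intermediate
20 | geraniol | CC(C)=CCC/C(C)=C/CO | starting material
21 | [(2S,3S)-3-methyl-3-(4-methylpent-3-en-1-yl)oxiran-2-yl]methanol | CC(C)=CCC[C@]1(C)O[C@H]1CO | intermediate
22 | (2R,3S)-2-(chloromethyl)-3-methyl-3-(4-methylpent-3-en-1-yl)oxirane | CC(C)=CCC[C@]1(C)O[C@H]1CCl | intermediate
23 | lithium (3S)-1-chloro-3,7-dimethylocta-1,6-dien-3-olate (C1=C2 geometry not defined) | CC(C)=CCC[C@](C)([O-])C=CCl.[Li+] | intermediate (not isolated)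
24 | (3S)-3,7-dimethyloct-6-en-1-yn-3-ol | CC(C)=CCC[C@](C)(O)C#C | intermediate
25 | bis(bromomagnesium) salt of 24 (bromomagnesium alkoxide and alkynylmagnesium bromide) | CC(C)=CCC[C@](C)(O[Mg]Br)C#C[Mg]Br | intermediate (not isolated)
26 | (6S,10E)-13-{(2S)-2,8-dimethyl-6-[(triisopropylsilyl)oxy]-2H-chromen-2-yl}-2,6,10-trimethyltrideca-2,10-dien-7-yn-6-ol | CC(C)=CCC[C@](C)(O)C#CC/C(C)=C/CC[C@@]1(C)C=Cc2cc(O[Si](C(C)C)(C(C)C)C(C)C)cc(C)c2O1 | intermediate
27 | (6S,7E,10E)-13-{(2S)-2,8-dimethyl-6-[(triisopropylsilyl)oxy]-2H-chromen-2-yl}-2,6,10-trimethyltrideca-2,7,10-trien-6-ol | CC(C)=CCC[C@](C)(O)/C=C/C/C(C)=C/CC[C@@]1(C)C=Cc2cc(O[Si](C(C)C)(C(C)C)C(C)C)cc(C)c2O1 | intermediate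
28 | (2S)-2-[(3E,6E,8S)-8-hydroxy-4,8,12-trimethyltrideca-3,6,11-trien-1-yl]-2,8-dimethyl-2H-chromen-6-ol | CC(C)=CCC[C@](C)(O)/C=C/C/C(C)=C/CC[C@@]1(C)C=Cc2cc(O)cc(C)c2O1 | target

## Step count and least certain steps

Total step count: 18. Longest linear sequence: 15 steps (steps 1–12 and 16–18, from 1). Alkynol 24 takes 3 steps from 20 (steps 13–15).

**Step 5 (key step).** Three things may go wrong.

- Deprotonation of the 2-methyl group of the cation may outrun addition at C2, so that conversion stalls. The cation also lacks the electron-withdrawing C2 substituent of the most reactive precedents.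
- Enantioface discrimination may be weak, because the methyl group and the C3–H edge differ little in size.
- Silyl triflate may ionise the acetal of 8, making it a second electrophile for the acetylide.

Fallback, from 3 to 13: annulation and resolution in place of asymmetric catalysis. Acetophenone 3 would be demethylated with BBr3 to 1-(2,5-dihydroxy-3-methylphenyl)ethan-1-one F1. Kabbe condensation of F1 with 5,5-dimethoxypentan-2-one (pyrrolidine, EtOH, reflux) would build the ring by enamine aldol addition and oxa-Michael closure and give racemic 2-(3,3-dimethoxypropyl)-6-hydroxy-2,8-dimethylchroman-4-one F2. Silylation (TIPSCl, imidazole) would give racemic 2-(3,3-dimethoxypropyl)-2,8-dimethyl-6-[(triisopropylsilyl)oxy]chroman-4-one F3. Preparative chromatography on a chiral stationary phase would deliver (S)-2-(3,3-dimethoxypropyl)-2,8-dimethyl-6-[(triisopropylsilyl)oxy]chroman-4-one F4. Hydrolysis of F4 under the conditions of step 7 returns to the route at 13. Half of the material is lost, but every operation is routine.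

**Step 16.** The alkynylcopper may attack the γ-carbon (C3') and give the branched SN2' isomer. Residual EtMgBr may transfer ethyl to the bromide. Metalation may be incomplete if the dimagnesium salt is poorly soluble.

Fallback, from 24 to 27: hydrostannation of 24 (Bu3SnH, PdCl2(PPh3)2 cat., THF) would give (1E,3S)-3,7-dimethyl-1-(tributylstannyl)octa-1,6-dien-3-ol F5. Stille coupling of F5 with bromide 19 (Pd2(dba)3, AsPh3, THF, 50 °C) joins sp2 to sp3 carbon with the E-alkene already in place. It reaches 27 directly and bypasses 26 and step 17.

**Step 17.** Hydroalumination of the hindered tertiary alkoxide may be slow. The forcing conditions then needed invite migration of the skipped enyne into conjugation and loss of the aryl silyl ether (the latter harmless).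

Fallback, from 26 to 28: ruthenium-catalysed trans-hydrosilylation ([Cp*Ru(MeCN)3]PF6 cat., (EtO)3SiH, CH2Cl2, 0 °C) would give (6S,7Z,10E)-13-{(2S)-2,8-dimethyl-6-[(triisopropylsilyl)oxy]-2H-chromen-2-yl}-2,6,10-trimethyl-8-(triethoxysilyl)trideca-2,7,10-trien-6-ol F6. F6 is drawn with silicon distal to the hydroxyl; either regioisomer leads to the same alkene. Treatment with Bu4NF and CuI in THF would remove the vinyl silicon with retention and the aryl silyl group in the same operation, arriving at 28.

**Step 10.** The acid that ionises C4 can also re-protonate the new chromene at C3, leading to dimerisation or oligomerisation of the electron-rich styrene.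

Fallback, from 16 to 17: activation and base-mediated elimination in place of acid ionisation. MsCl and Et3N (CH2Cl2, 0 °C) would give ethyl (2E)-5-{(2S)-2,8-dimethyl-4-[(methylsulfonyl)oxy]-6-[(triisopropylsilyl)oxy]chroman-2-yl}-2-methylpent-2-enoate F7, which DBU would eliminate to 17 without free acid.

**Step 6.** C2–O hydrogenolysis may occur at the half-reduced stage, where the tertiary aryl ether is allylic on the palladium surface, and the aryl ketone may be over-reduced.

Fallback, from 11 to 12: metal-free transfer of hydrogen from diimide, generated from dipotassium azodicarboxylate (KO2CN=NCO2K) and AcOH in EtOH at rt. Diimide saturates the alkyne by concerted syn-addition and has no pathway for C–O cleavage or carbonyl reduction. No new compound is involved.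

## Further compounds

F1 | step 5 | 1-(2,5-dihydroxy-3-methylphenyl)ethan-1-one | CC(=O)c1cc(O)cc(C)c1O
F2 | step 5 | racemic 2-(3,3-dimethoxypropyl)-6-hydroxy-2,8-dimethylchroman-4-one | COC(CCC1(C)CC(=O)c2cc(O)cc(C)c2O1)OC
F3 | step 5 | racemic 2-(3,3-dimethoxypropyl)-2,8-dimethyl-6-[(triisopropylsilyl)oxy]chroman-4-one | COC(CCC1(C)CC(=O)c2cc(O[Si](C(C)C)(C(C)C)C(C)C)cc(C)c2O1)OC
F4 | step 5 | (S)-2-(3,3-dimethoxypropyl)-2,8-dimethyl-6-[(triisopropylsilyl)oxy]chroman-4-one | COC(OC)CC[C@@]1(C)CC(=O)c2cc(O[Si](C(C)C)(C(C)C)C(C)C)cc(C)c2O1
F5 | step 16 | (1E,3S)-3,7-dimethyl-1-(tributylstannyl)octa-1,6-dien-3-ol | CC(C)=CCC[C@](C)(O)/C=C/[Sn](CCCC)(CCCC)CCCC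
F6 | step 17 | (6S,7Z,10E)-13-{(2S)-2,8-dimethyl-6-[(triisopropylsilyl)oxy]-2H-chromen-2-yl}-2,6,10-trimethyl-8-(triethoxysilyl)trideca-2,7,10-trien-6-ol | CC(C)=CCC[C@](C)(O)/C=C(\[Si](OCC)(OCC)OCC)C/C(C)=C/CC[C@@]1(C)C=Cc2cc(O[Si](C(C)C)(C(C)C)C(C)C)cc(C)c2O1
F7 | step 10 | ethyl (2E)-5-{(2S)-2,8-dimethyl-4-[(methylsulfonyl)oxy]-6-[(triisopropylsilyl)oxy]chroman-2-yl}-2-methylpent-2-enoate | CCOC(=O)/C(C)=C/CC[C@@]1(C)CC(OS(C)(=O)=O)c2cc(O[Si](C(C)C)(C(C)C)C(C)C)cc(C)c2O1
F0 | step 6 | none | none
A1 | alternative 1 | (S)-2,8-dimethyl-2-(4-methylpent-3-en-1-yl)-2H-chromen-6-ol | CC(C)=CCC[C@@]1(C)C=Cc2cc(O)cc(C)c2O1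
A2 | alternative 1 | pentacarbonyl{[(3Z,5S)-5,9-dimethyldeca-3,8-dien-1-yn-5-yl]oxy(prop-1-en-2-yl)methylidene}chromium | C=C(C)C(=[Cr])O[C@@](C)(CCC=C(C)C)/C=C\C#C.[C-]#[O+].[C-]#[O+].[C-]#[O+].[C-]#[O+].[C-]#[O+]
A3 | alternative 2 | (S)-2-allyl-2,8-dimethyl-6-[(triisopropylsilyl)oxy]chroman-3-one | C=CC[C@@]1(C)C(=O)Cc2cc(O[Si](C(C)C)(C(C)C)C(C)C)cc(C)c2O1
A4 | alternative 2 | (S)-2-allyl-2,7-dimethyl-5-[(triisopropylsilyl)oxy]benzofuran-3(2H)-one | C=CC[C@@]1(C)C(=O)c2cc(O[Si](C(C)C)(C(C)C)C(C)C)cc(C)c2O1
A5 | alternative 3 | (6S,7E,10E)-13-{(2S)-6-[(tert-butyldimethylsilyl)oxy]-2,8-dimethyl-2H-chromen-2-yl}-2,6,10-trimethyltrideca-2,7,10-trien-6-ol | CC(C)=CCC[C@](C)(O)/C=C/C/C(C)=C/CC[C@@]1(C)C=Cc2cc(O[Si](C)(C)C(C)(C)C)cc(C)c2O1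
A6 | alternative 3 | tert-butyl({(2S)-2,8-dimethyl-2-[(3E)-4-methylhept-3-en-6-yn-1-yl]-2H-chromen-6-yl}oxy)dimethylsilane | C#CC/C(C)=C/CC[C@@]1(C)C=Cc2cc(O[Si](C)(C)C(C)(C)C)cc(C)c2O1
A7 | alternative 3 | 6-methylhept-5-en-2-one | CC(C)=CCCC(C)=O
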